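Readings and results are calculated for substances that don't exist; noise was put on by code.

A small charge of coupling partner was my starting point.

| setting | south-west | south | south-east | red | green | blue |
|---|---|---|---|---|---|---|
| substrate | 5 mM | 5 mM | 5 mM | 5.0 mM | 5.0 mM | 5.0 mM |
| coupling partner | 2.6 mM (in portions, 4) | 5.1 mM (in portions, 4) | 7.7 mM (in portions, 4) | 2.50 mM (in portions, 4) | 6.00 mM (in portions, 4) | 10.0 mM (in portions, 4) |
| remark | run made earlier; portions every 1.2 s | run made earlier; portions every 1.2 s | run made earlier; portions every 1.2 s | the portions of coupling partner follow each other after 1.2 s, the first at the start | the portions of coupling partner follow each other after 1.2 s, the first at the start | the portions of coupling partner follow each other after 1.2 s, the first at the start |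
| time |  |  |  | 10 min | 10 min | 10 min |

| run | time / min | mono adduct / % | substrate / % |
|---|---|---|---|
| south-west | 0.667 | 39.6 | 57.0 |
| south-west | 2.00 | 44.1 | 53.7 |
| south-west | 3.00 | 44.7 | 53.9 |
| south-west | 5.00 | 45.1 | 54.0 |
| south-west | 8.00 | 44.5 | 54.0 |
| south | 0.500 | 53.5 | 31.1 |
| south | 1.00 | 64.0 | 23.6 |
| south | 2.00 | 70.9 | 19.8 |
| south | 4.00 | 74.8 | 18.4 |
| south | 8.00 | 74.6 | 18.4 |
| south-east | 1.33 | 66.6 | 5.1 |
| south-east | 3.00 | 72.7 | 2.0 |
| south-east | 4.00 | 73.5 | 1.6 |
| south-east | 6.00 | 74.4 | 1.5 |
| south-east | 8.00 | 74.3 | 0.9 |

(each reading ± 0.3 percentage points)

- on the list of suspects stand: substrate + coupling partner -> mono adduct; coupling partner + mono adduct <-> bis adduct; coupling partner -> decomposed reagent; coupling partner + mono adduct -> over-reaction product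

1. which of these holds the largest part of the substrate at the end of red (substrate / bis adduct / mono adduct)
2. which of these holds the largest part of the substrate at the end of green (substrate / bis adduct / mono adduct)
3. which of these holds the largest part of the substrate at the end of blue (substrate / bis adduct / mono adduct)
4. amount of mono adduct at the end of red, in percent of the substrate charged

In south-west I had added 2.6 mM of coupling partner, in 4 portions, to 5 mM of substrate, and the mono adduct lay flat, at 45.1% after 5.00 min. The bench rule is that of a titration: each portion buys the same amount of product. From that run I read Y = 0.867, the mono adduct made per coupling partner charged. Red has a ratio of partner to substrate of 0.500, so Y gave me 43.4% of mono adduct.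

Then I went round once more. That answer leaves about 56.6% of the substrate, close to the 54.0% of south-west. In south the substrate ended lower, at 18.4%, and Y read lower too, at 0.733. Red's charge of 2.50 mM lies near the 2.6 mM of south-west, so I kept Y and my figure.

The rule also has an outer border. Y times the ratio reaches the whole substrate at a ratio of 1.15. Green stands at 1.20, and there the rule promises 104% of the substrate, which the charge cannot give. For green and blue I looked at the runs instead: mono adduct stayed above substrate in south-east, 74.3% against 0.9%.

The forecast named substrate for red, mono adduct for green and mono adduct for blue, with 43.2% of mono adduct in red, saying “Mono per partner charged is about 0.86”. My figure stood higher.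

Red ended with 55.4% substrate and 43.3% mono adduct, so Y there came to 0.865. Green and blue ended with mono adduct on top, at 79.3% and 58.3%.

    substrate + coupling partner → mono adduct (k = 26.5 L mol⁻¹ s⁻¹)
    coupling partner + mono adduct ⇌ bis adduct (K = 330 L mol⁻¹, k = 20.5 L mol⁻¹ s⁻¹)
    coupling partner → decomposed reagent (k = 0.00922 s⁻¹)
    coupling partner + mono adduct → over-reaction product (k = 2.65 L mol⁻¹ s⁻¹)

Reckoned at the substrate left in red, capture of coupling partner, the limiting reagent, stands at 0.0734 s⁻¹ per partner, against 0.00922 s⁻¹ for its decay. That ratio is 7.96, and decay took 0.205 mM of the 2.50 mM charged. A neighbour of red with 2.0 mM of substrate has a ratio of 1.25, past the border, where Y promises 108%; it gave 75.9% of mono adduct.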